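**Retrosynthetic overview**
1. The thiazine dioxide ring comes last. Hypotaurine adds (sulfur first, then nitrogen) to a 6,7-disubstituted 1,4-naphthoquinone, which is unmasked from a 1,4-dimethoxynaphthalene.
2. The dienol lactone is traced back to an isomeric lactone in which the same two C=C bonds sit inside ring A as a cyclohexa-1,3-diene. A hydride-catalysed double-bond walk connects the two, with no redox change.
3. Key (4+3) disconnection of the seven-membered lactone: cutting O–CH (exocyclic carbon) and aryl C–C (quaternary) gives 3-bromo-5,8-dimethoxy-2-naphthoic acid and (2,6-dimethylcyclohexa-2,5-dienyl)methyl mesylate.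
4. Enabling feature: in ring A the carbon bearing the exocyclic CH–O is flanked by two methyl-bearing carbons, the quaternary C and the vinylic C–CH3. Ring A therefore hides a mirror-symmetric 2,6-dimethylcyclohexadienylmethyl unit with two enantiotopic C(CH3)=CH groups, and the carboxyl group ortho to the aryl–C bond serves as both nucleophile and tether.
5. Ring order: naphthalene (aryne Diels–Alder); ring A bought as a benzene ring and Birch reduced; lactone ring (key step); quinone; thiazine ring.

Key step: step 7

The route is written for the BINAP enantiomer that selects the alkene leading to the (S)-configured quaternary carbon of the target. A test run shows which enantiomer this is.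

Step 1
Reactants: 1 1,2,4,5-tetrabromobenzene; 2 2-methoxyfuran
Product: 6 6,7-dibromo-4-methoxynaphthalen-1-ol, via 2,4,5-tribromophenyllithium 3 (not isolated), via 4,5-dibromobenzyne 4 (not isolated), via bridged ketal cycloadduct 5 (not isolated)
Conditions: n-BuLi (1.05 equiv), toluene, −23 °C to rt; then cat. HCl, THF/H2O, rt
Reagents that add atoms: none
Why: Bromine–lithium exchange and loss of LiBr give a symmetric aryne whose Diels–Alder reaction with the electron-rich furan forms a bridged ketal that opens and aromatises under mild acid (aryne Diels–Alder/aromatisation), and the symmetry of the aryne removes any regiochemical question.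

Step 2
Reactants: 6 6,7-dibromo-4-methoxynaphthalen-1-ol
Product: 7 6,7-dibromo-1,4-dimethoxynaphthalene
Conditions: MeI, K2CO3, acetone, reflux
Reagents that add atoms: iodomethane, CI
Why: Williamson O-methylation of the air-sensitive naphthol masks the later quinone as its dimethyl ether and makes the two bromine atoms equivalent.

Step 3
Reactants: 7 6,7-dibromo-1,4-dimethoxynaphthalene
Product: 10 3-bromo-5,8-dimethoxynaphthalene-2-carboxylic acid, via arylmagnesium chloride 8 (not isolated), via chloromagnesium carboxylate 9 (not isolated)
Conditions: i-PrMgCl·LiCl (1.05 equiv), THF, −15 °C; CO2 (g); then 1 M HCl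
Reagents that add atoms: carbon dioxide, O=C=O
Why: Bromine–magnesium exchange is accelerated by the ortho bromine and stops after one exchange, the ortho-bromoaryl Grignard reagent does not collapse to an aryne at this temperature, and carboxylation of the symmetric substrate can give only one regioisomer (halogen–metal exchange/carboxylation).

Step 4
Reactants: 11 2,6-dimethylbenzoic acid
Product: 12 2,6-dimethylcyclohexa-2,5-diene-1-carboxylic acid
Conditions: Li, NH3 (l)/THF, −78 °C; then solid NH4Cl
Reagents that add atoms: none
Why: Birch reduction of a benzoic acid delivers hydrogen para and ipso to the carboxylate, which leaves both methyl groups on the remaining double bonds and gives the mirror-symmetric, unconjugated diene.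

Step 5
Reactants: 12 2,6-dimethylcyclohexa-2,5-diene-1-carboxylic acid
Product: 13 (2,6-dimethylcyclohexa-2,5-dien-1-yl)methanol
Conditions: LiAlH4, Et2O, 0 °C to rt; then H2O
Reagents that add atoms: none
Why: Hydride reduction of the carboxylic acid to the primary alcohol leaves isolated alkenes untouched, and the carboxylate formed first protects the doubly allylic position against base-induced conjugation.

Step 6
Reactants: 13 (2,6-dimethylcyclohexa-2,5-dien-1-yl)methanol
Product: 14 (2,6-dimethylcyclohexa-2,5-dien-1-yl)methyl methanesulfonate
Conditions: MsCl, Et3N, CH2Cl2, 0 °C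
Reagents that add atoms: methanesulfonyl chloride, CS(=O)(=O)Cl
Why: Sulfonylation of an unhindered primary alcohol is fast at 0 °C and turns the exocyclic carbon into an SN2 electrophile without touching the diene.

Step 7
Reactants: 10 3-bromo-5,8-dimethoxynaphthalene-2-carboxylic acid; 14 (2,6-dimethylcyclohexa-2,5-dien-1-yl)methyl methanesulfonate
Product: 16 cis-fused tetracyclic lactone (seven-membered ring O–CH2–CH–C(CH3)(aryl)–C3–C2–C(=O) on the 5,8-dimethoxynaphthalene; ring A is a cyclohexa-1,3-diene CH=CH–CH=C(CH3); quaternary carbon R, adjacent CH S), via dienylmethyl bromonaphthoate ester 15 (not isolated)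
Conditions: Cs2CO3 (1.1 equiv), NMP, 50 °C; then, same flask, Pd2(dba)3·CHCl3 (5 mol %), BINAP (12 mol %, the enantiomer that gives 16), Ag3PO4 (2 equiv), 90 °C
Reagents that add atoms: none
Why: Deprotonated 10 displaces the primary mesylate of 14 (SN2) and so makes the O–CH2 bond of ester 15; once the palladium and silver salts are in the flask, the C–Br bond of 15 adds to the zerovalent palladium–BINAP complex, Ag3PO4 removes bromide, the cationic arylpalladium inserts one ring alkene with the aryl group going to the methyl-bearing carbon, and syn β-hydride elimination toward the ring CH2 gives the conjugated diene. The closest known reaction type is the asymmetric intramolecular Heck desymmetrisation of prochiral cyclohexa-1,4-dienes, run here directly after a carboxylate alkylation, so that a four-atom O–C(=O)–C=C unit and a three-carbon CH2–CH–C(CH3) unit are joined in a formal (4+3) annulation. The one ring closed is the seven-membered lactone, in the 7-exo-trig mode; the 8-endo alternative would place palladium on a tertiary carbon and build a larger ring, and no other alkene is within reach. The quaternary stereocentre is set by the C2-symmetric diphosphine, which decides which of the two enantiotopic C(CH3)=CH groups binds to palladium, while the adjacent CH stereocentre follows from the tether, because the aryl group can reach only the ring face that carries the CH2O arm (cis fusion). The step needs chemoselectivity between the two electrophilic sites, secured by the order of events (the mesylate reacts at 50 °C before any catalyst is present), and it needs the new diene to stay where it forms, secured because palladium sits on the face opposite to the ring-fusion hydrogen and cannot eliminate it.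

Step 8
Reactants: 16 cis-fused tetracyclic lactone
Product: 17 (S)-dienol lactone (ring A: C(CH3)=CH–CH2–CH2–C(CH3)(aryl)–C(=CH–O); enol lactone O–C(=O) on C2 of the 5,8-dimethoxynaphthalene)
Conditions: RuHCl(CO)(PPh3)3 (10 mol %), toluene, 110 °C
Reagents that add atoms: none
Why: In this ruthenium hydride dienyl isomerisation, reversible hydroruthenation from the face that carries the ring-fusion hydrogen gives η3-allyl complexes whose β-hydride elimination removes first that hydrogen and then one OCH2 hydrogen, so both double bonds walk to the expected thermodynamic sink (an s-trans dienol ester with two trisubstituted alkenes conjugated to the acyloxy oxygen), while the quaternary carbon has no hydrogen, blocks any further walk and keeps its configuration, and the CH stereocentre is erased as planned.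

Step 9
Reactants: 17 (S)-dienol lactone
Product: 18 (S)-naphthoquinone lactone (6,7-disubstituted 1,4-naphthoquinone)
Conditions: (NH4)2Ce(NO3)6 (2.5 equiv), MeCN/H2O, 0 °C
Reagents that add atoms: water, O
Why: Oxidative demethylation of the hydroquinone dimethyl ether (two one-electron oxidations, attack of water, loss of methanol) is fast at 0 °C and should outrun oxidation of the acyloxy diene, whose oxygen lone pair is tied up by the aroyl group.

Step 10
Reactants: 18 (S)-naphthoquinone lactone; 19 hypotaurine (2-aminoethanesulfinic acid)
Product: 23 CNP0348176.1, via sulfonyl hydroquinone 20 (not isolated), via aminoethylsulfonyl quinone 21 (not isolated), via cyclised hydroquinone 22 (not isolated)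
Conditions: EtOH/MeCN/H2O, air (O2 as terminal oxidant, reduced to water), rt
Reagents that add atoms: none
Why: Michael addition of the soft sulfinate sulfur to the quinone CH that lies β to the more electrophilic carbonyl (the one para to the lactone C=O, not the one para to the alkyl-bearing carbon), air reoxidation, intramolecular aza-Michael addition of the amine to the remaining quinone CH and a second air oxidation build the 1,1-dioxo-1,4-thiazine ring in the required orientation, and the zwitterionic reagent offers too little free amine to open the enol lactone.

**Compound list**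
1 | 1,2,4,5-tetrabromobenzene | Brc1cc(Br)c(Br)cc1Br | starting material
2 | 2-methoxyfuran | COc1ccco1 | starting material
3 | 2,4,5-tribromophenyllithium | [Li]c1cc(Br)c(Br)cc1Br | intermediate
4 | 4,5-dibromobenzyne | BrC1=CC#CC=C1Br | intermediate
5 | 6,7-dibromo-1-methoxy-1,4-epoxy-1,4-dihydronaphthalene (bridged ketal cycloadduct, racemic) | COC12C=CC(O1)c1cc(Br)c(Br)cc12 | intermediate
6 | 6,7-dibromo-4-methoxynaphthalen-1-ol | COc1ccc(O)c2cc(Br)c(Br)cc12 | intermediate
7 | 6,7-dibromo-1,4-dimethoxynaphthalene | COc1ccc(OC)c2cc(Br)c(Br)cc12 | intermediate
8 | (3-bromo-5,8-dimethoxynaphthalen-2-yl)magnesium chloride | COc1ccc(OC)c2cc([Mg]Cl)c(Br)cc12 | intermediate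
9 | chloromagnesium 3-bromo-5,8-dimethoxy-2-naphthoate | COc1ccc(OC)c2cc(C(=O)O[Mg]Cl)c(Br)cc12 | intermediate
10 | 3-bromo-5,8-dimethoxynaphthalene-2-carboxylic acid | COc1ccc(OC)c2cc(C(=O)O)c(Br)cc12 | intermediate
11 | 2,6-dimethylbenzoic acid | Cc1cccc(C)c1C(=O)O | starting material
12 | 2,6-dimethylcyclohexa-2,5-diene-1-carboxylic acid | CC1=CCC=C(C)C1C(=O)O | intermediate
13 | (2,6-dimethylcyclohexa-2,5-dien-1-yl)methanol | CC1=CCC=C(C)C1CO | intermediate
14 | (2,6-dimethylcyclohexa-2,5-dien-1-yl)methyl methanesulfonate | CC1=CCC=C(C)C1COS(C)(=O)=O | intermediate
15 | (2,6-dimethylcyclohexa-2,5-dien-1-yl)methyl 3-bromo-5,8-dimethoxy-2-naphthoate | CC1=CCC=C(C)C1COC(=O)c1cc2c(OC)ccc(OC)c2cc1Br | intermediate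
16 | cis-fused Heck lactone, quaternary C (R), adjacent CH (S) | CC1=CC=C[C@]2(C)[C@H]1COC(=O)c1cc3c(OC)ccc(OC)c3cc12 | intermediate
17 | (S)-dienol lactone, dimethoxynaphthalene stage | CC1=CCC[C@]2(C)C1=COC(=O)c1cc3c(OC)ccc(OC)c3cc12 | intermediate
18 | (S)-naphthoquinone lactone | CC1=CCC[C@]2(C)C1=COC(=O)c1cc3C(=O)C=CC(=O)c3cc12 | intermediate
19 | hypotaurine | NCCS(=O)O | starting material
20 | (S)-2-(2-aminoethylsulfonyl)naphthalene-1,4-diol lactone | CC1=CCC[C@]2(C)C1=COC(=O)c1cc3c(O)c(S(=O)(=O)CCN)cc(O)c3cc12 | intermediate
21 | (S)-2-(2-aminoethylsulfonyl)-1,4-naphthoquinone lactone | CC1=CCC[C@]2(C)C1=COC(=O)c1cc3C(=O)C(S(=O)(=O)CCN)=CC(=O)c3cc12 | intermediate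
22 | (S)-thiazine-fused naphthalene-1,4-diol lactone | CC1=CCC[C@]2(C)C1=COC(=O)c1cc3c(O)c4c(c(O)c3cc12)NCCS4(=O)=O | intermediate
23 | CNP0348176.1, (S) | CC1=CCC[C@]2(C)C1=COC(=O)c1cc3c(cc12)C(=O)C1=C(C3=O)S(=O)(=O)CCN1 | target

**Step count:** 10 steps in total. The longest linear sequence is 7 steps (1, 2, 3, 7, 8, 9, 10, or equally 4, 5, 6, 7, 8, 9, 10).

**Steps most likely to fail**

Step 7. The seven-membered ring closure may be slow, because the ester prefers the rotamer that holds the aryl bromide and the alkenes apart. Hydrodebromination, hydrogen transfer from the diene with aromatisation of ring A, or elimination of the mesylate may then compete. The ligand may also discriminate poorly between the two enantiotopic alkenes. The fallback gives up both the one-pot format and catalyst control of configuration. It sets out from 10 and 13. A Mitsunobu esterification (PPh3, DIAD, THF) gives 15, now isolated. A ligand-free Heck cyclisation (Pd(OAc)2, n-Bu4NCl, KOAc, DMF, 80 °C) gives the racemic cis-fused lactone F1. Preparative chromatography on a chiral stationary phase then delivers the required enantiomer, and the route is rejoined at 16.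

Step 8. The double-bond walk may stall at the intermediate ring diene. Alternatively, a β-acyloxy elimination from the ruthenium allyl may open the lactone before the enol ester is reached. The fallback replaces the isomerisation by a redox sequence of known steps and sets out from 16.
- Diimide (2-nitrobenzenesulfonyl hydrazide, Et3N, CH2Cl2) reduces only the disubstituted alkene to the monoene lactone F2.
- LiOH (THF/H2O) opens it to the hydroxy acid F3.
- Dess–Martin periodinane gives the aldehyde acid F4, which is in equilibrium with its lactol.
- Ac2O, NaOAc, 80 °C closes and dehydrates it toward the ring alkene, and the route is rejoined at 17.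

Step 10. First attack by nitrogen, or attack of sulfur at the other quinone CH, would lead to the regioisomeric thiazine. Free amine may also open the enol lactone. The fallback separates the two bond formations and sets out from 18 and 19.
- Boc2O and NaOH convert 19 into sodium N-Boc-hypotaurinate F5.
- F5 can add to 18 only through sulfur (EtOH/H2O/AcOH) and gives the Boc-protected sulfonyl hydroquinone F6, at which stage any regioisomer can be removed.
- Ag2O oxidises it to the Boc-protected sulfonyl quinone F7.
- CF3CO2H in CH2Cl2 at 0 °C frees the amine, and the route is rejoined at 21.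
- 21 closes to 23 on neutralisation with NaHCO3 in air.

**Further compounds**
F1 | step 7 | racemic cis-fused Heck lactone | CC1=CC=C[C@]2(C)[C@H]1COC(=O)c1cc3c(OC)ccc(OC)c3cc12.CC1=CC=C[C@@]2(C)[C@@H]1COC(=O)c1cc3c(OC)ccc(OC)c3cc12
F2 | step 8 | monoene lactone (disubstituted alkene of 16 reduced) | CC1=CCC[C@]2(C)[C@H]1COC(=O)c1cc3c(OC)ccc(OC)c3cc12
F3 | step 8 | hydroxy acid from lactone opening | CC1=CCC[C@@](C)(c2cc3c(OC)ccc(OC)c3cc2C(=O)O)[C@H]1CO
F4 | step 8 | aldehyde acid (formyl-bearing carbon epimerisable) | CC1=CCC[C@@](C)(c2cc3c(OC)ccc(OC)c3cc2C(=O)O)C1C=O
F5 | step 10 | sodium N-Boc-hypotaurinate | CC(C)(C)OC(=O)NCCS(=O)[O-].[Na+]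
F6 | step 10 | Boc-protected sulfonyl hydroquinone | CC1=CCC[C@]2(C)C1=COC(=O)c1cc3c(O)c(S(=O)(=O)CCNC(=O)OC(C)(C)C)cc(O)c3cc12
F7 | step 10 | Boc-protected sulfonyl quinone | CC1=CCC[C@]2(C)C1=COC(=O)c1cc3C(=O)C(S(=O)(=O)CCNC(=O)OC(C)(C)C)=CC(=O)c3cc12
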